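**Retrosynthetic overview**

1. The target is the ferulate of a (2S,3R,4R)-oxolane (O1, C2 syringyl, C3 CH2O arm, C4 guaiacylmethyl, C5 H2; 2,3-trans, 3,4-cis). The ester C–O bond is made last (Mitsunobu), and C4 is set just before by hydrogenating an exocyclic (E)-benzylidene at C4 from the face away from the C3 arm.
2. Structural feature used: oxolane C5 is a bare CH2 held between O1 and C4, so it can be delivered as carbon monoxide, while C4 and its exocyclic benzylic carbon are the two sp carbons of a guaiacyl-capped alkyne.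
3. Key disconnection: O1–C5 and C5–C4 together, by palladium cyclocarbonylation of anti homopropargylic alcohol 13 with CO to the (E)-α-benzylidene lactone 15. This is the only ring-forming step (the benzene rings are bought); the lactone carbonyl is then reduced to the C5 methylene.
4. Alcohol 13 comes from a palladium/indium propargylation that makes the C2–C3 bond and both stereocentres: (S)-propargylic mesylate 9 (from vanillin, silyloxyacetaldehyde and an ynone transfer hydrogenation) plus O-benzylsyringaldehyde 11.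

Key step: step 9

Assumption (chemistry): step 8 is taken to follow the usual course of such propargylations, namely anti SN2′ entry of palladium, retention on transfer to indium and a closed SE2′ addition. This means net inversion at the mesylate carbon, so the (S)-mesylate is the enantiomer required.

**Route**

Step 1
Reactants: 1 vanillin
Product: 2 4-(benzyloxy)-3-methoxybenzaldehyde
Conditions: BnBr, K2CO3, DMF, 60 °C
Reagents that add atoms: benzyl bromide, BrCc1ccccc1
Why: Williamson ether synthesis on the acidic phenoxide with a benzylic bromide, the aldehyde being inert to K2CO3.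

Step 2
Reactants: 2 4-(benzyloxy)-3-methoxybenzaldehyde
Product: 3 1-(benzyloxy)-4-(2,2-dibromoethenyl)-2-methoxybenzene
Conditions: CBr4, PPh3, CH2Cl2, 0 °C
Reagents that add atoms: carbon tetrabromide, BrC(Br)(Br)Br
Why: Corey–Fuchs dibromo-olefination, in which the ylide Ph3P=CBr2 formed from PPh3 and CBr4 undergoes a Wittig reaction with the aryl aldehyde while the ethers are untouched.

Step 3
Reactants: 3 1-(benzyloxy)-4-(2,2-dibromoethenyl)-2-methoxybenzene, 4 (tert-butyldimethylsilyloxy)acetaldehyde
Product: 6 rac-4-[4-(benzyloxy)-3-methoxyphenyl]-1-(tert-butyldimethylsilyloxy)but-3-yn-2-ol, via lithium arylacetylide 5 (not isolated)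
Conditions: n-BuLi (2.1 equiv), THF, −78 °C; then 4, −78 °C to rt; H2O quench
Reagents that add atoms: none
Why: Second stage of the Corey–Fuchs sequence (bromine–lithium exchange, Fritsch–Buttenberg–Wiechell 1,2-shift and deprotonation) gives acetylide 5, which should add 1,2 to aldehyde 4 at −78 °C faster than it enolises it; the carbinol centre is racemic here and is erased in step 4.

Step 4
Reactants: 6 rac-4-[4-(benzyloxy)-3-methoxyphenyl]-1-(tert-butyldimethylsilyloxy)but-3-yn-2-ol
Product: 7 4-[4-(benzyloxy)-3-methoxyphenyl]-1-(tert-butyldimethylsilyloxy)but-3-yn-2-one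
Conditions: activated MnO2 (excess), CH2Cl2, rt
Reagents that add atoms: none
Why: MnO2 oxidation is selective for activated (propargylic) alcohols and leaves silyl and benzyl ethers alone.

Step 5
Reactants: 7 4-[4-(benzyloxy)-3-methoxyphenyl]-1-(tert-butyldimethylsilyloxy)but-3-yn-2-one
Product: 8 (2S)-4-[4-(benzyloxy)-3-methoxyphenyl]-1-(tert-butyldimethylsilyloxy)but-3-yn-2-ol
Conditions: Ru[(R,R)-TsNCH(Ph)CH(Ph)NH](p-cymene) (2 mol %), i-PrOH, rt
Reagents that add atoms: none
Why: Noyori asymmetric transfer hydrogenation of an alkynyl ketone, in which the alkynyl group takes the place of the aryl group of aryl ketones in the outer-sphere hydride/proton transfer, so the (R,R) catalyst should give the carbinol that is (S) here (CH2OSi outranks the alkynyl carbon) without touching the alkyne.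

Step 6
Reactants: 8 (2S)-4-[4-(benzyloxy)-3-methoxyphenyl]-1-(tert-butyldimethylsilyloxy)but-3-yn-2-ol
Product: 9 (2S)-4-[4-(benzyloxy)-3-methoxyphenyl]-1-(tert-butyldimethylsilyloxy)but-3-yn-2-yl methanesulfonate
Conditions: MsCl, Et3N, CH2Cl2, −78 to −20 °C; used crude
Reagents that add atoms: methanesulfonyl chloride, CS(=O)(=O)Cl
Why: O-sulfonylation of a secondary alcohol breaks no bond at carbon, so the configuration is retained.

Step 7
Reactants: 10 syringaldehyde
Product: 11 4-(benzyloxy)-3,5-dimethoxybenzaldehyde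
Conditions: BnBr, K2CO3, DMF, 60 °C
Reagents that add atoms: benzyl bromide, BrCc1ccccc1
Why: Williamson ether synthesis, the flanked phenoxide still being alkylated readily by a benzylic bromide in DMF.

Step 8
Reactants: 9 (2S)-4-[4-(benzyloxy)-3-methoxyphenyl]-1-(tert-butyldimethylsilyloxy)but-3-yn-2-yl methanesulfonate, 11 4-(benzyloxy)-3,5-dimethoxybenzaldehyde
Product: 13 (1S,2R)-1-[4-(benzyloxy)-3,5-dimethoxyphenyl]-4-[4-(benzyloxy)-3-methoxyphenyl]-2-[(tert-butyldimethylsilyloxy)methyl]but-3-yn-1-ol (anti), via allenylindium reagent 12 (not isolated)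
Conditions: Pd(OAc)2 (5 mol %), PPh3 (5 mol %), InI (1.5 equiv), THF–HMPA 3:1, rt
Reagents that add atoms: none
Why: Marshall-type umpolung propargylation, in which zerovalent palladium formed in situ displaces the mesylate anti (SN2′), InI takes over the allenyl group with retention to give the (Sa)-allenylindium 12, and 12 adds to the aldehyde through a closed six-membered SE2′ transition state with the aldehyde aryl group turned away from the CH2OSi substituent, which sets the propargylic centre (R, net inversion of the mesylate carbon) and the carbinol centre (S, anti) together.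

Step 9
Reactants: 13 (1S,2R)-1-[4-(benzyloxy)-3,5-dimethoxyphenyl]-4-[4-(benzyloxy)-3-methoxyphenyl]-2-[(tert-butyldimethylsilyloxy)methyl]but-3-yn-1-ol, 14 carbon monoxide
Product: 15 (3E,4R,5S)-5-[4-(benzyloxy)-3,5-dimethoxyphenyl]-3-[4-(benzyloxy)-3-methoxybenzylidene]-4-[(tert-butyldimethylsilyloxy)methyl]oxolan-2-one
Conditions: CO (7 bar), PdCl2(PPh3)2 (5 mol %), SnCl2 (anhydrous, 5 mol %), MeCN, 70 °C
Reagents that add atoms: none
Why: This is a palladium-catalysed cyclocarbonylation of a homopropargylic alcohol to an α-alkylidene-γ-butyrolactone, the closest known case being the PdCl2/PPh3/SnCl2 synthesis of α-methylene and α-alkylidene lactones from but-3-yn-1-ols. Divalent palladium takes up CO and the carbinol oxygen to become a Pd–C(=O)OR species with loss of HCl, the alkyne then adds cis across the Pd–acyl bond, and the HCl protonolyses the vinyl–palladium bond with retention and returns the catalyst. The single ring of the route closes in the 5-exo-dig mode: the acyl carbon joins the alkyne carbon nearer the carbinol, so the future O1–C5 and C5–C4 bonds form in one operation and palladium is left on the aryl-bearing carbon. No stereocentre is created and no bond to the two centres from step 8 is broken, while cis addition followed by retentive protonolysis places H cis and the guaiacyl group trans to the carbonyl, i.e. the (E) alkene. The step needs exo rather than 6-endo insertion and carbonylation rather than direct 5-endo attack of the hydroxyl on the alkyne; the three-atom link between oxygen and alkyne allows only the exo cis-insertion without strain, and CO pressure with phosphine and SnCl3 ligands should keep palladium as the carboalkoxy complex rather than as a free π-acid. The planar C4 obtained here is what lets hydrogen set the 3,4-cis relation in step 12.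

Step 10
Reactants: 15 (3E,4R,5S)-5-[4-(benzyloxy)-3,5-dimethoxyphenyl]-3-[4-(benzyloxy)-3-methoxybenzylidene]-4-[(tert-butyldimethylsilyloxy)methyl]oxolan-2-one
Product: 16 (3E,4R,5S)-5-[4-(benzyloxy)-3,5-dimethoxyphenyl]-3-[4-(benzyloxy)-3-methoxybenzylidene]-4-[(tert-butyldimethylsilyloxy)methyl]oxolan-2-ol (anomer mixture)
Conditions: i-Bu2AlH (1.2 equiv), CH2Cl2, −78 °C; aq. potassium sodium tartrate
Reagents that add atoms: none
Why: Partial 1,2-reduction of a lactone by i-Bu2AlH, whose tetrahedral aluminium hemiacetal persists at −78 °C until work-up, so the lactol rather than the diol should result and the ethers are inert.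

Step 11
Reactants: 16 (3E,4R,5S)-5-[4-(benzyloxy)-3,5-dimethoxyphenyl]-3-[4-(benzyloxy)-3-methoxybenzylidene]-4-[(tert-butyldimethylsilyloxy)methyl]oxolan-2-ol
Product: 17 (2S,3R,4E)-2-[4-(benzyloxy)-3,5-dimethoxyphenyl]-4-[4-(benzyloxy)-3-methoxybenzylidene]-3-[(tert-butyldimethylsilyloxy)methyl]oxolane
Conditions: Et3SiH (3 equiv), BF3·OEt2 (1.5 equiv), CH2Cl2, −78 °C
Reagents that add atoms: none
Why: Ionic (Kursanov–Parnes-type) deoxygenation of a lactol, in which BF3 ionises the anomeric hydroxyl to an allylic oxocarbenium ion that Et3SiH should reduce at the oxygen-bearing carbon, as in Ferrier-type reductions, keeping the styrene conjugation and both stereocentres.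

Step 12
Reactants: 17 (2S,3R,4E)-2-[4-(benzyloxy)-3,5-dimethoxyphenyl]-4-[4-(benzyloxy)-3-methoxybenzylidene]-3-[(tert-butyldimethylsilyloxy)methyl]oxolane
Product: 18 4-[(2S,3R,4R)-3-[(tert-butyldimethylsilyloxy)methyl]-4-(4-hydroxy-3-methoxybenzyl)oxolan-2-yl]-2,6-dimethoxyphenol
Conditions: H2 (1 atm), 10% Pd/C, EtOAc, rt
Reagents that add atoms: none
Why: Heterogeneous hydrogenation with concurrent hydrogenolysis of the two aryl benzyl ethers; the benzylidene aryl is cis to C3, so allylic 1,3-strain pushes the CH2OSi arm over one face and hydrogen should add to the other, setting C4 (R) with the guaiacylmethyl group cis to the C3 arm, while the cyclic benzylic ether at C2 cleaves far more slowly than O-benzyl aryl ethers under neutral conditions.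

Step 13
Reactants: 18 4-[(2S,3R,4R)-3-[(tert-butyldimethylsilyloxy)methyl]-4-(4-hydroxy-3-methoxybenzyl)oxolan-2-yl]-2,6-dimethoxyphenol
Product: 19 4-[(2S,3R,4R)-4-(4-hydroxy-3-methoxybenzyl)-3-(hydroxymethyl)oxolan-2-yl]-2,6-dimethoxyphenol
Conditions: Bu4NF (3 equiv), THF, 0 °C to rt, under argon; aq. work-up
Reagents that add atoms: none
Why: Fluoride-induced cleavage of a primary silyl ether driven by the Si–F bond, the phenols being only deprotonated reversibly.

Step 14
Reactants: 19 4-[(2S,3R,4R)-4-(4-hydroxy-3-methoxybenzyl)-3-(hydroxymethyl)oxolan-2-yl]-2,6-dimethoxyphenol, 20 (E)-ferulic acid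
Product: 21 [(2S,3R,4R)-2-(4-hydroxy-3,5-dimethoxyphenyl)-4-(4-hydroxy-3-methoxybenzyl)oxolan-3-yl]methyl (E)-3-(4-hydroxy-3-methoxyphenyl)prop-2-enoate
Conditions: PPh3 (1.5 equiv), DIAD (1.5 equiv), THF, 0 °C to rt
Reagents that add atoms: none
Why: Mitsunobu esterification, in which the only aliphatic alcohol is activated as its alkoxyphosphonium ion and displaced by the ferulate carboxylate, the one pronucleophile acidic enough (pKa about 4.5 against about 10 for the phenols) to be engaged, so the three phenols stay free and the (E)-cinnamate and ring stereocentres are untouched.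

**Compound list**

1 | vanillin (4-hydroxy-3-methoxybenzaldehyde) | COc1cc(C=O)ccc1O | starting material
2 | 4-(benzyloxy)-3-methoxybenzaldehyde | COc1cc(C=O)ccc1OCc1ccccc1 | intermediate
3 | 1-(benzyloxy)-4-(2,2-dibromoethenyl)-2-methoxybenzene | COc1cc(C=C(Br)Br)ccc1OCc1ccccc1 | intermediate
4 | (tert-butyldimethylsilyloxy)acetaldehyde | CC(C)(C)[Si](C)(C)OCC=O | starting material
5 | lithium [4-(benzyloxy)-3-methoxyphenyl]acetylide (not isolated) | [Li]C#Cc1ccc(OCc2ccccc2)c(OC)c1 | intermediate
6 | rac-4-[4-(benzyloxy)-3-methoxyphenyl]-1-(tert-butyldimethylsilyloxy)but-3-yn-2-ol | CC(C)(C)[Si](C)(C)OCC(O)C#Cc1ccc(OCc2ccccc2)c(OC)c1 | intermediate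
7 | 4-[4-(benzyloxy)-3-methoxyphenyl]-1-(tert-butyldimethylsilyloxy)but-3-yn-2-one | CC(C)(C)[Si](C)(C)OCC(=O)C#Cc1ccc(OCc2ccccc2)c(OC)c1 | intermediate
8 | (2S)-4-[4-(benzyloxy)-3-methoxyphenyl]-1-(tert-butyldimethylsilyloxy)but-3-yn-2-ol | CC(C)(C)[Si](C)(C)OC[C@@H](O)C#Cc1ccc(OCc2ccccc2)c(OC)c1 | intermediate
9 | (2S)-4-[4-(benzyloxy)-3-methoxyphenyl]-1-(tert-butyldimethylsilyloxy)but-3-yn-2-yl methanesulfonate | CC(C)(C)[Si](C)(C)OC[C@@H](OS(C)(=O)=O)C#Cc1ccc(OCc2ccccc2)c(OC)c1 | intermediate
10 | syringaldehyde (4-hydroxy-3,5-dimethoxybenzaldehyde) | COc1cc(C=O)cc(OC)c1O | starting material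
11 | 4-(benzyloxy)-3,5-dimethoxybenzaldehyde | COc1cc(C=O)cc(OC)c1OCc1ccccc1 | intermediate
12 | (Sa)-{1-[4-(benzyloxy)-3-methoxyphenyl]-4-(tert-butyldimethylsilyloxy)buta-1,2-dien-1-yl}indium iodide methanesulfonate (not isolated) | CC(C)(C)[Si](C)(C)OCC([H])=[C@]=C([In](I)OS(C)(=O)=O)c1ccc(OCc2ccccc2)c(OC)c1 | intermediate
13 | (1S,2R)-1-[4-(benzyloxy)-3,5-dimethoxyphenyl]-4-[4-(benzyloxy)-3-methoxyphenyl]-2-[(tert-butyldimethylsilyloxy)methyl]but-3-yn-1-ol (anti) | CC(C)(C)[Si](C)(C)OC[C@H]([C@H](O)c1cc(OC)c(OCc2ccccc2)c(OC)c1)C#Cc1ccc(OCc2ccccc2)c(OC)c1 | intermediate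
14 | carbon monoxide | [C-]#[O+] | starting material
15 | (3E,4R,5S)-5-[4-(benzyloxy)-3,5-dimethoxyphenyl]-3-[4-(benzyloxy)-3-methoxybenzylidene]-4-[(tert-butyldimethylsilyloxy)methyl]oxolan-2-one | O=C1O[C@H](c2cc(OC)c(OCc3ccccc3)c(OC)c2)[C@@H](CO[Si](C)(C)C(C)(C)C)/C1=C\c1ccc(OCc2ccccc2)c(OC)c1 | intermediate
16 | (3E,4R,5S)-5-[4-(benzyloxy)-3,5-dimethoxyphenyl]-3-[4-(benzyloxy)-3-methoxybenzylidene]-4-[(tert-butyldimethylsilyloxy)methyl]oxolan-2-ol (anomer mixture) | OC1O[C@H](c2cc(OC)c(OCc3ccccc3)c(OC)c2)[C@@H](CO[Si](C)(C)C(C)(C)C)/C1=C\c1ccc(OCc2ccccc2)c(OC)c1 | intermediate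
17 | (2S,3R,4E)-2-[4-(benzyloxy)-3,5-dimethoxyphenyl]-4-[4-(benzyloxy)-3-methoxybenzylidene]-3-[(tert-butyldimethylsilyloxy)methyl]oxolane | C1O[C@H](c2cc(OC)c(OCc3ccccc3)c(OC)c2)[C@@H](CO[Si](C)(C)C(C)(C)C)/C1=C\c1ccc(OCc2ccccc2)c(OC)c1 | intermediate
18 | 4-[(2S,3R,4R)-3-[(tert-butyldimethylsilyloxy)methyl]-4-(4-hydroxy-3-methoxybenzyl)oxolan-2-yl]-2,6-dimethoxyphenol | CC(C)(C)[Si](C)(C)OC[C@H]1[C@@H](Cc2ccc(O)c(OC)c2)CO[C@@H]1c1cc(OC)c(O)c(OC)c1 | intermediate
19 | 4-[(2S,3R,4R)-4-(4-hydroxy-3-methoxybenzyl)-3-(hydroxymethyl)oxolan-2-yl]-2,6-dimethoxyphenol | OC[C@H]1[C@@H](Cc2ccc(O)c(OC)c2)CO[C@@H]1c1cc(OC)c(O)c(OC)c1 | intermediate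
20 | (E)-ferulic acid | COc1cc(/C=C/C(=O)O)ccc1O | starting material
21 | [(2S,3R,4R)-2-(4-hydroxy-3,5-dimethoxyphenyl)-4-(4-hydroxy-3-methoxybenzyl)oxolan-3-yl]methyl (E)-3-(4-hydroxy-3-methoxyphenyl)prop-2-enoate | COc1cc(/C=C/C(=O)OC[C@H]2[C@@H](Cc3ccc(O)c(OC)c3)CO[C@@H]2c2cc(OC)c(O)c(OC)c2)ccc1O | target

**Totals**

Total step count: 14. Longest linear sequence: 13 steps (steps 1–6 and 8–14, from vanillin); step 7 lies on the convergent branch.

**Steps most likely to fail**

Step 9 (key step). The hydroxyl may attack the palladium-activated alkyne directly (5-endo cycloisomerisation to a dihydrofuran) faster than the hindered benzylic alcohol is carbonylated, or the trace HCl may ionise the benzylic carbinol. Fallback, from 13 back to 15: acylation with ethyl chloroformate and pyridine would give the ethyl carbonate F1. Treating F1 with Ti(O-i-Pr)4 and i-PrMgCl (2 equiv per titanium) in Et2O at −50 to −20 °C would form a divalent titanium–alkyne complex (titanacyclopropene). Its carbon nearer the carbonate should attack the carbonate carbonyl in an intramolecular nucleophilic acyl substitution, expelling ethoxide. Aqueous protonolysis of the remaining vinyl–titanium bond, which is cis to the new C–C bond, would then give lactone 15 with the same (E) geometry. This cyclisation is established for 3-alkynyl carbonates and needs neither CO nor acid.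

Step 8. An aryl group on the metal-bearing allenyl carbon may allow racemisation of the allenylpalladium or allenylindium species and so erode enantiopurity. The aromatic, electron-rich aldehyde may be discriminated poorly between anti and syn transition states. The propargyl-metal tautomer may also lose the silyloxy group by 1,4-elimination. Fallback, from 8 back to 13: methyl chloroformate and pyridine would give the methyl carbonate F2. Copper-catalysed anti SN2′ borylation (CuO-t-Bu with Xantphos as catalyst, monovalent copper; B2pin2, THF, rt) would convert F2 into the isolable, configurationally stable (Ra)-allenylboronate F3. Heating F3 with aldehyde 11 in toluene at 60–80 °C should effect allenylboration through a closed six-membered transition state and give 13 after work-up. The stereochemical course (anti SN2′, then closed SE2′) is the same as in the main route, but the boron reagent neither racemises nor eliminates.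

Step 11. Hydride may be delivered to the benzylic end of the allylic oxocarbenium ion, giving an endocyclic enol ether. BF3 may also ionise the benzylic C2–O bond (epimerisation, ring opening or over-reduction) or strip the silyl ether. Fallback, from 15 back to 17: reduction with excess i-Bu2AlH (3 equiv, CH2Cl2, −78 to 0 °C) would give the allylic diol F4. Selective sulfonylation of its primary allylic hydroxyl (TsCl, Et3N, cat. DMAP, CH2Cl2, 0 °C) would give the primary tosylate F5. NaH in THF should then close the ring by intramolecular Williamson etherification (5-exo-tet) through the C2 alkoxide, giving 17 without any cationic intermediate and without touching C2.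

**Further compounds**

F1 | step 9 | (1S,2R)-1-[4-(benzyloxy)-3,5-dimethoxyphenyl]-4-[4-(benzyloxy)-3-methoxyphenyl]-2-[(tert-butyldimethylsilyloxy)methyl]but-3-yn-1-yl ethyl carbonate | CC(C)(C)[Si](C)(C)OC[C@H]([C@H](OC(=O)OCC)c1cc(OC)c(OCc2ccccc2)c(OC)c1)C#Cc1ccc(OCc2ccccc2)c(OC)c1
F2 | step 8 | (2S)-4-[4-(benzyloxy)-3-methoxyphenyl]-1-(tert-butyldimethylsilyloxy)but-3-yn-2-yl methyl carbonate | CC(C)(C)[Si](C)(C)OC[C@@H](OC(=O)OC)C#Cc1ccc(OCc2ccccc2)c(OC)c1
F3 | step 8 | (Ra)-2-{1-[4-(benzyloxy)-3-methoxyphenyl]-4-(tert-butyldimethylsilyloxy)buta-1,2-dien-1-yl}-4,4,5,5-tetramethyl-1,3,2-dioxaborolane | CC(C)(C)[Si](C)(C)OCC([H])=[C@]=C(B1OC(C)(C)C(C)(C)O1)c1ccc(OCc2ccccc2)c(OC)c1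
F4 | step 11 | (1S,2R,3E)-1-[4-(benzyloxy)-3,5-dimethoxyphenyl]-3-[4-(benzyloxy)-3-methoxybenzylidene]-2-[(tert-butyldimethylsilyloxy)methyl]butane-1,4-diol | O[C@H](c1cc(OC)c(OCc2ccccc2)c(OC)c1)[C@@H](CO[Si](C)(C)C(C)(C)C)/C(CO)=C\c1ccc(OCc2ccccc2)c(OC)c1
F5 | step 11 | (2E,3R,4S)-4-[4-(benzyloxy)-3,5-dimethoxyphenyl]-2-[4-(benzyloxy)-3-methoxybenzylidene]-3-[(tert-butyldimethylsilyloxy)methyl]-4-hydroxybutyl 4-methylbenzenesulfonate | O[C@H](c1cc(OC)c(OCc2ccccc2)c(OC)c1)[C@@H](CO[Si](C)(C)C(C)(C)C)/C(COS(=O)(=O)c1ccc(C)cc1)=C\c1ccc(OCc2ccccc2)c(OC)c1
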